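**Retrosynthetic overview**

1. The five benzyl ethers are removed last. The C3–C3'' bond is cut next: two (2S)-flavanones, 13 (5,7-dioxygenated half) and 17 (7-oxygenated half), are joined through a temporary O–Si–O tether and coupled oxidatively. Each new centre should form trans to the aryl group on its own C2, so two S centres lead to 3R,3''R.
2. The pyranone of the 5,7-dihydroxy half (O1''–C2''–C3''–C4''–C4a''–C8a'') is made by a two-atom ring expansion. Its O1''–C2''–C3''–C4''(=O) segment is a β-hydroxy acid and is stored as the strained (S)-oxetan-2-one 4. C4a'' and C8a'' are adjacent carbons of the phloroglucinol ring A'' and arrive as aryne 11, whose benzyloxy group next to the triple bond (the later 5''-oxygen) fixes the direction of insertion into the acyl C–O bond.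
3. C2'' is set by asymmetric transfer hydrogenation of β-keto ester 1. C2 is set by asymmetric conjugate addition of boronic acid 16 to chromone 15.
4. Ring order: oxetanone (step 3), then ring A'' and its pyranone in one operation (step 7). The pyranone of the 7-hydroxy half is bought as a chromone and made stereogenic (step 9). No ring is formed after that; C3–C3'' follows in step 12.

Key step: step 7

Remark: unprimed locants denote the 7-hydroxyflavanone half and doubly primed locants the 5,7-dihydroxyflavanone half; 1, 5, 14 and 16 are taken to be purchasable.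

**Route**

Step 1
Reactants: 1 ethyl 3-[4-(benzyloxy)phenyl]-3-oxopropanoate
Product: 2 ethyl (3S)-3-[4-(benzyloxy)phenyl]-3-hydroxypropanoate
Conditions: RuCl(p-cymene)[(S,S)-TsDPEN] (1 mol%), HCO2H/Et3N (5:2), DMF, 40 °C
Reagents that add atoms: none
Why: Asymmetric transfer hydrogenation of an aryl ketone with the Ru/TsDPEN catalyst; the (S,S) ligand should deliver hydride to the face that gives the S carbinol, as with simple aryl ketones, and this carbon becomes C2''.

Step 2
Reactants: 2 ethyl (3S)-3-[4-(benzyloxy)phenyl]-3-hydroxypropanoate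
Product: 3 (3S)-3-[4-(benzyloxy)phenyl]-3-hydroxypropanoic acid
Conditions: LiOH·H2O, THF/H2O (3:1), 0 °C to rt; then 1 M HCl to pH 3
Reagents that add atoms: lithium hydroxide [Li+].[OH-]
Why: Ester saponification; the carbinol centre is not touched, and cold, brief treatment limits retro-aldol cleavage.

Step 3
Reactants: 3 (3S)-3-[4-(benzyloxy)phenyl]-3-hydroxypropanoic acid
Product: 4 (4S)-4-[4-(benzyloxy)phenyl]oxetan-2-one
Conditions: PhSO2Cl (2 equiv), pyridine, 0–4 °C, 16 h; cold work-up
Reagents that add atoms: none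
Why: β-Lactonisation by carboxyl activation (mixed sulfonic anhydride); the hydroxyl attacks the activated acyl carbon, so the C–O bond at the carbinol is not broken and S is retained.

Step 4
Reactants: 5 3,5-bis(benzyloxy)phenol
Product: 6 3,5-bis(benzyloxy)phenyl N-(propan-2-yl)carbamate
Conditions: iPrNCO (1.5 equiv), Et3N (0.2 equiv), CH2Cl2, rt
Reagents that add atoms: isopropyl isocyanate CC(C)N=C=O
Why: Base-catalysed addition of a phenol to an isocyanate (carbamoylation) installs a strong ortho-directing group that can later be removed under mild base.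

Step 5
Reactants: 6 3,5-bis(benzyloxy)phenyl N-(propan-2-yl)carbamate
Product: 8 3,5-bis(benzyloxy)-2-(trimethylsilyl)phenyl N-(propan-2-yl)carbamate, via N-silyl carbamate 7 (not isolated)
Conditions: TBSOTf (1.1 equiv), TMEDA, Et2O, 0 °C to rt; then n-BuLi (2 equiv), TMEDA, −78 °C; TMSCl (3.5 equiv), −78 °C to rt; aq NaHSO4 work-up
Reagents that add atoms: chlorotrimethylsilane C[Si](C)(C)Cl
Why: Directed ortho-metalation of the carbamate after N-silylation in the flask; the position between the carbamate oxygen and a benzyloxy group (C2, equivalent to C6) is the only one ortho to the carbamate and is doubly activated, and the acidic work-up removes the N-silyl group.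

Step 6
Reactants: 8 3,5-bis(benzyloxy)-2-(trimethylsilyl)phenyl N-(propan-2-yl)carbamate
Product: 10 3,5-bis(benzyloxy)-2-(trimethylsilyl)phenyl trifluoromethanesulfonate, via phenol 9 (not isolated)
Conditions: DBU (1.5 equiv), Et2NH (1.2 equiv), MeCN, 40 °C; then PhNTf2 (1.5 equiv), rt
Reagents that add atoms: N-phenylbis(trifluoromethanesulfonimide) O=S(=O)(N(c1ccccc1)S(=O)(=O)C(F)(F)F)C(F)(F)F
Why: E1cB cleavage of the secondary carbamate (the isocyanate is trapped by diethylamine) followed by O-triflation of the phenoxide in the same pot gives the ortho-silylaryl triflate, a fluoride-triggered aryne precursor.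

Step 7
Reactants: 4 (4S)-4-[4-(benzyloxy)phenyl]oxetan-2-one; 10 3,5-bis(benzyloxy)-2-(trimethylsilyl)phenyl trifluoromethanesulfonate
Product: 13 (2S)-5,7-bis(benzyloxy)-2-[4-(benzyloxy)phenyl]chroman-4-one, via aryne 11 (not isolated), via acyl fluoride alkoxide 12 (not isolated)
Conditions: CsF (3 equiv), MeCN, 0 °C to rt; 10 (1.3 equiv) added over 2 h; quenched at pH 7
Reagents that add atoms: none
Why: Proposed new method: fluoride should both release 3,5-bis(benzyloxy)benzyne 11 from 10 and reversibly open the strained acyl C–O bond of 4 to the cesium alkoxide/acyl fluoride 12; the alkoxide should add to the aryne carbon remote from the flanking benzyloxy group, and the aryl anion so formed should attack the acyl fluoride, so that the two aryne carbons are inserted into the O1–C2(=O) bond of the oxetan-2-one and the four-membered lactone becomes the six-membered pyranone (ring O, C4, C3 and C2 of 4 become O1'', C2'', C3'' and C4''; the aryne supplies C4a'', C8a'' and the rest of ring A''). The closest known reaction types are the two-carbon ring expansion of cyclic β-keto esters by aryne acyl-alkylation, aryne insertion into the N–C(=O) bond of amides and β-lactams, the carboxylic acid/aryne C–O insertion to o-hydroxyaryl ketones and the phenoxide/aryne/ester annulation to xanthones; what is new is the use of the acyl C–O bond of a β-lactone. The pyranone closes by 6-exo-trig acyl substitution of the aryl anion at the acyl fluoride, fluoride is returned and acts as a relay, and the release of the lactone strain should make the sequence irreversible. No stereocentre is formed: C2'' should keep the S configuration of 4 because neither its C–O nor its C–C bonds are broken. The step needs regioselective addition to the unsymmetrical aryne, which the benzyloxy group next to the triple bond secures by aryne distortion and by inductive stabilisation of the anion on the flanked carbon (this places the ketone next to the 5''-oxygen), and it needs acyl–oxygen and not alkyl–oxygen opening of the lactone, which the hard fluoride and the strain at the carbonyl favour.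

Step 8
Reactants: 14 7-hydroxy-4H-chromen-4-one
Product: 15 7-(benzyloxy)-4H-chromen-4-one
Conditions: BnBr (1.2 equiv), K2CO3 (1.5 equiv), DMF, rt
Reagents that add atoms: benzyl bromide BrCc1ccccc1
Why: Williamson etherification of the only acidic hydroxyl; the chromone is stable to carbonate base.

Step 9
Reactants: 15 7-(benzyloxy)-4H-chromen-4-one; 16 [4-(benzyloxy)phenyl]boronic acid
Product: 17 (2S)-7-(benzyloxy)-2-[4-(benzyloxy)phenyl]chroman-4-one
Conditions: Pd(OCOCF3)2 (5 mol%), (R)-t-BuPyOx (6 mol%), NH4PF6 (30 mol%), H2O (5 equiv), ClCH2CH2Cl, 60 °C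
Reagents that add atoms: none
Why: Palladium-catalysed asymmetric conjugate addition of an arylboronic acid to a chromone with a pyridine–oxazoline ligand; the tert-butyl group of the ligand controls the face of aryl transfer to C2, the R ligand is chosen as the enantiomer expected to give 2S, and protonation of the palladium enolate releases the flavanone without passing through a ring-opened chalcone.

Step 10
Reactants: 17 (2S)-7-(benzyloxy)-2-[4-(benzyloxy)phenyl]chroman-4-one
Product: 18 chloro{[(2S)-7-(benzyloxy)-2-[4-(benzyloxy)phenyl]-2H-chromen-4-yl]oxy}di(propan-2-yl)silane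
Conditions: LiN(iPr)2 (1.05 equiv), THF, −78 °C, 30 min; cannulated into iPr2SiCl2 (5 equiv), THF, −78 °C to rt; volatiles removed under vacuum, used crude
Reagents that add atoms: dichlorodi(propan-2-yl)silane CC(C)[Si](Cl)(Cl)C(C)C
Why: Kinetic enolisation and O-silylation (silyl enol ether formation); at −78 °C the lithium enolate should not expel the ring phenoxide, so C2 stays S, and inverse addition to excess dichlorosilane stops at the monochloride.

Step 11
Reactants: 13 (2S)-5,7-bis(benzyloxy)-2-[4-(benzyloxy)phenyl]chroman-4-one; 18 chloro{[(2S)-7-(benzyloxy)-2-[4-(benzyloxy)phenyl]-2H-chromen-4-yl]oxy}di(propan-2-yl)silane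
Product: 19 {[(2S)-5,7-bis(benzyloxy)-2-[4-(benzyloxy)phenyl]-2H-chromen-4-yl]oxy}{[(2S)-7-(benzyloxy)-2-[4-(benzyloxy)phenyl]-2H-chromen-4-yl]oxy}di(propan-2-yl)silane
Conditions: 13, LiN(iPr)2 (1.05 equiv), THF, −78 °C, 30 min; then 18 in THF, −78 °C to 0 °C
Reagents that add atoms: none
Why: Second silyl enol ether formation by displacement of the remaining Si–Cl by the lithium enolate of 13; the resulting unsymmetrical silyl bis-enol ether is the temporary O–Si–O tether that brings C3 and C3'' together and excludes homocoupling.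

Step 12
Reactants: 19 {[(2S)-5,7-bis(benzyloxy)-2-[4-(benzyloxy)phenyl]-2H-chromen-4-yl]oxy}{[(2S)-7-(benzyloxy)-2-[4-(benzyloxy)phenyl]-2H-chromen-4-yl]oxy}di(propan-2-yl)silane
Product: 20 (2S,3R,2'S,3'R)-5,7,7'-tris(benzyloxy)-2,2'-bis[4-(benzyloxy)phenyl]-[3,3'-bichromane]-4,4'-dione
Conditions: (NH4)2Ce(NO3)6 (2.2 equiv), NaHCO3 (4.4 equiv), MeCN/EtCN (6:1), −10 °C, 15 min
Reagents that add atoms: none
Why: Oxidative coupling of a silyl bis-enol ether (intramolecular oxidative enolate heterocoupling): one-electron oxidation of one enol ether, C–C bond formation to the other enol carbon through a seven-membered O–Si–O-bridged transition state, a second oxidation and loss of silicon should give the 1,4-diketone; C3 and C3'' are each set by bond formation anti to the aryl group on the neighbouring C2 or C2'' (2,3-trans), and since both are α to a ketone a cis isomer can still equilibrate to trans.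

Step 13
Reactants: 20 (2S,3R,2'S,3'R)-5,7,7'-tris(benzyloxy)-2,2'-bis[4-(benzyloxy)phenyl]-[3,3'-bichromane]-4,4'-dione
Product: 21 (2S,3R,2'S,3'R)-5,7,7'-trihydroxy-2,2'-bis(4-hydroxyphenyl)-[3,3'-bichromane]-4,4'-dione (CNP0138443.1)
Conditions: H2 (1 atm), 10% Pd/C, EtOAc/MeOH (1:1), rt
Reagents that add atoms: none
Why: Hydrogenolysis of the five benzyl ethers under neutral conditions, which avoids the base-induced retro-oxa-Michael ring opening that would epimerise C2 and C2''.

**Compound list**

1 | ethyl 3-[4-(benzyloxy)phenyl]-3-oxopropanoate | CCOC(=O)CC(=O)c1ccc(OCc2ccccc2)cc1 | starting material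
2 | ethyl (3S)-3-[4-(benzyloxy)phenyl]-3-hydroxypropanoate | CCOC(=O)C[C@H](O)c1ccc(OCc2ccccc2)cc1 | intermediate
3 | (3S)-3-[4-(benzyloxy)phenyl]-3-hydroxypropanoic acid | OC(=O)C[C@H](O)c1ccc(OCc2ccccc2)cc1 | intermediate
4 | (4S)-4-[4-(benzyloxy)phenyl]oxetan-2-one | O=C1C[C@@H](c2ccc(OCc3ccccc3)cc2)O1 | intermediate
5 | 3,5-bis(benzyloxy)phenol | Oc1cc(OCc2ccccc2)cc(OCc2ccccc2)c1 | starting material
6 | 3,5-bis(benzyloxy)phenyl N-(propan-2-yl)carbamate | CC(C)NC(=O)Oc1cc(OCc2ccccc2)cc(OCc2ccccc2)c1 | intermediate
7 | 3,5-bis(benzyloxy)phenyl N-[tert-butyl(dimethyl)silyl]-N-(propan-2-yl)carbamate | CC(C)N(C(=O)Oc1cc(OCc2ccccc2)cc(OCc2ccccc2)c1)[Si](C)(C)C(C)(C)C | intermediate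
8 | 3,5-bis(benzyloxy)-2-(trimethylsilyl)phenyl N-(propan-2-yl)carbamate | CC(C)NC(=O)Oc1cc(OCc2ccccc2)cc(OCc2ccccc2)c1[Si](C)(C)C | intermediate
9 | 3,5-bis(benzyloxy)-2-(trimethylsilyl)phenol | C[Si](C)(C)c1c(O)cc(OCc2ccccc2)cc1OCc1ccccc1 | intermediate
10 | 3,5-bis(benzyloxy)-2-(trimethylsilyl)phenyl trifluoromethanesulfonate | C[Si](C)(C)c1c(OS(=O)(=O)C(F)(F)F)cc(OCc2ccccc2)cc1OCc1ccccc1 | intermediate
11 | 3,5-bis(benzyloxy)benzyne (1,2-didehydro-3,5-bis(benzyloxy)benzene) | C1#CC(OCc2ccccc2)=CC(OCc2ccccc2)=C1 | intermediate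
12 | cesium (1S)-1-[4-(benzyloxy)phenyl]-3-fluoro-3-oxopropan-1-olate | [Cs+].[O-][C@@H](CC(F)=O)c1ccc(OCc2ccccc2)cc1 | intermediate
13 | (2S)-5,7-bis(benzyloxy)-2-[4-(benzyloxy)phenyl]chroman-4-one | O=C1C[C@@H](c2ccc(OCc3ccccc3)cc2)Oc2cc(OCc3ccccc3)cc(OCc3ccccc3)c12 | intermediate
14 | 7-hydroxy-4H-chromen-4-one | O=c1ccoc2cc(O)ccc12 | starting material
15 | 7-(benzyloxy)-4H-chromen-4-one | O=c1ccoc2cc(OCc3ccccc3)ccc12 | intermediate
16 | [4-(benzyloxy)phenyl]boronic acid | OB(O)c1ccc(OCc2ccccc2)cc1 | starting material
17 | (2S)-7-(benzyloxy)-2-[4-(benzyloxy)phenyl]chroman-4-one | O=C1C[C@@H](c2ccc(OCc3ccccc3)cc2)Oc2cc(OCc3ccccc3)ccc12 | intermediate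
18 | chloro{[(2S)-7-(benzyloxy)-2-[4-(benzyloxy)phenyl]-2H-chromen-4-yl]oxy}di(propan-2-yl)silane | CC(C)[Si](Cl)(OC1=C[C@@H](c2ccc(OCc3ccccc3)cc2)Oc2cc(OCc3ccccc3)ccc12)C(C)C | intermediate
19 | {[(2S)-5,7-bis(benzyloxy)-2-[4-(benzyloxy)phenyl]-2H-chromen-4-yl]oxy}{[(2S)-7-(benzyloxy)-2-[4-(benzyloxy)phenyl]-2H-chromen-4-yl]oxy}di(propan-2-yl)silane | CC(C)[Si](OC1=C[C@@H](c2ccc(OCc3ccccc3)cc2)Oc2cc(OCc3ccccc3)ccc12)(OC1=C[C@@H](c2ccc(OCc3ccccc3)cc2)Oc2cc(OCc3ccccc3)cc(OCc3ccccc3)c12)C(C)C | intermediate
20 | (2S,3R,2'S,3'R)-5,7,7'-tris(benzyloxy)-2,2'-bis[4-(benzyloxy)phenyl]-[3,3'-bichromane]-4,4'-dione | O=C1c2ccc(OCc3ccccc3)cc2O[C@H](c2ccc(OCc3ccccc3)cc2)[C@H]1[C@H]1C(=O)c2c(OCc3ccccc3)cc(OCc3ccccc3)cc2O[C@@H]1c1ccc(OCc2ccccc2)cc1 | intermediate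
21 | (2S,3R,2'S,3'R)-5,7,7'-trihydroxy-2,2'-bis(4-hydroxyphenyl)-[3,3'-bichromane]-4,4'-dione | O=C1c2ccc(O)cc2O[C@H](c2ccc(O)cc2)[C@H]1[C@H]1C(=O)c2c(O)cc(O)cc2O[C@@H]1c1ccc(O)cc1 | target

**Step count**

Total: 13 steps. Longest linear sequence: 7 steps (1 → 2 → 3 → 4 → 13 → 19 → 20 → 21; steps 1, 2, 3, 7, 11, 12, 13).

**Steps most likely to fail**

Step 7. Fluoride may open the lactone at the benzylic C–O bond instead of the acyl C–O bond. The p-alkoxybenzylic carbon may ionise with loss of CO2. The ring-opened alkoxide may also fragment or eliminate before it meets the aryne. In each case either no annulation occurs or C2'' loses its configuration. The fallback uses known chemistry and gives up the lactone: it would set out from boronic acid 16 and purchasable 5,7-dihydroxy-4H-chromen-4-one. The chromone would be dibenzylated (BnBr, K2CO3, DMF, 60 °C) to 5,7-bis(benzyloxy)-4H-chromen-4-one F1. Rhodium-catalysed asymmetric 1,4-addition of 16 to F1 ([Rh(OH)(cod)]2, an electron-poor atropisomeric bisphosphine of the handedness that gives 2S, toluene/H2O) would then give 13, and the route would continue at step 11.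

Step 12. After one-electron oxidation the doubly activated C2–H of the 4-silyloxy-2H-chromenes may be lost, which aromatises the unit to a flavone. The radical cation may also be desilylated back to the ketone before the C–C bond forms, and facial control at C3 and C3'' may be incomplete. The fallback would set out from 17 and 13. Soft enolisation (TMSOTf, Et3N, CH2Cl2, 0 °C) would give {[(2S)-7-(benzyloxy)-2-[4-(benzyloxy)phenyl]-2H-chromen-4-yl]oxy}trimethylsilane F2 and {[(2S)-5,7-bis(benzyloxy)-2-[4-(benzyloxy)phenyl]-2H-chromen-4-yl]oxy}trimethylsilane F3. F2 would be converted with PhI(OH)OTs and BF3·OEt2 at −78 °C into its umpoled enolonium species, and F3 would be added as the nucleophile. This is a two-electron enolate heterocoupling that needs neither a tether nor a radical cation, and it would come back to the route at 20.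

Step 11. The lithium enolate of 13 may expel the ring phenoxide (β-elimination to the chalcone phenoxide) while silyl transfer to the hindered chlorosilane is still slow. That would open the pyranone and scramble C2''. The same process threatens step 10. The fallback would set out from 17 and avoid metal enolates altogether: amine-mediated soft enolisation with iPr2Si(OTf)2 (1.0 equiv, Et3N, CH2Cl2, −78 °C) would give {[(2S)-7-(benzyloxy)-2-[4-(benzyloxy)phenyl]-2H-chromen-4-yl]oxy}di(propan-2-yl)silyl trifluoromethanesulfonate F4 in place of 18. Addition of 13 and more Et3N would then give 19, and the route would continue at step 12.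

**Further compounds**

F1 | step 7 | 5,7-bis(benzyloxy)-4H-chromen-4-one | O=c1ccoc2cc(OCc3ccccc3)cc(OCc3ccccc3)c12
F2 | step 12 | {[(2S)-7-(benzyloxy)-2-[4-(benzyloxy)phenyl]-2H-chromen-4-yl]oxy}trimethylsilane | C[Si](C)(C)OC1=C[C@@H](c2ccc(OCc3ccccc3)cc2)Oc2cc(OCc3ccccc3)ccc12
F3 | step 12 | {[(2S)-5,7-bis(benzyloxy)-2-[4-(benzyloxy)phenyl]-2H-chromen-4-yl]oxy}trimethylsilane | C[Si](C)(C)OC1=C[C@@H](c2ccc(OCc3ccccc3)cc2)Oc2cc(OCc3ccccc3)cc(OCc3ccccc3)c12
F4 | step 11 | {[(2S)-7-(benzyloxy)-2-[4-(benzyloxy)phenyl]-2H-chromen-4-yl]oxy}di(propan-2-yl)silyl trifluoromethanesulfonate | CC(C)[Si](OS(=O)(=O)C(F)(F)F)(OC1=C[C@@H](c2ccc(OCc3ccccc3)cc2)Oc2cc(OCc3ccccc3)ccc12)C(C)C
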